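Ring A (C1 with the exocyclic CH2, C2, C3, C4 with the side chain, ring-fusion atoms C5 and C6) is read as a masked cyclohexenone: C1 is a latent ketone, C2 its α-carbon, and C3, C4 and the whole side chain are (S)-citronellal. In one operation an amine-catalysed Michael addition to methyl vinyl ketone gives a 1,5-keto-aldehyde (C1 ketone, C3 aldehyde) that, in the same flask, closes ring A by aldol condensation between C2 and C3, with C4 set by the catalyst. The enone is then moved to C5/C6, from which the seven-membered rings B and C are attached by two conjugate additions and two ring-closing metatheses.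

Key step: step 1

Labels used below: ring B = C5, C6, C7, C8, C9, C10, C11 (C10 is the one-carbon bridge); ring C = C9, C10, C11, C15, C14, C13, C12; C9=C12 is the bridgehead double bond and C15 carries the second exocyclic CH2.

Remark (assumption): the (R)-configured diphenylprolinol methyl ether is taken to shield the enamine face in the same sense as in the known additions of aldehyde enamines to nitroalkenes; this sense gives the C4 configuration drawn.

Step 1
Reactants: 1 (S)-citronellal; 2 methyl vinyl ketone
Product: 4 (4R)-4-[(2S)-6-methylhept-5-en-2-yl]cyclohex-2-en-1-one, via keto-aldehyde 3 (not isolated)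
Conditions: (R)-2-[methoxy(diphenyl)methyl]pyrrolidine (5 mol %), ethyl 3,4-dihydroxybenzoate (20 mol %), neat, 4 °C; excess 2 removed in vacuo; then KOH, n-Bu4NOH (cat.), Et2O/THF/H2O, reflux
Reagents that add atoms: none
Why: The amine turns 1 into its (E)-enamine, which adds through its open face to the hydrogen-bond-activated enone 2 (Michael addition) to give 3; hydroxide then enolizes the methyl ketone at CH3, this enolate attacks the aldehyde carbon and water is lost by E1cB (intramolecular aldol condensation, the second half of a Robinson-type annulation well known for aldehyde/methyl vinyl ketone pairs). Ring A closes in the 6-(enolendo)-exo-trig mode by forming C2–C3. The only new stereocentre, C4, is set in the Michael step by the catalyst, whose methoxy(diphenyl)methyl group blocks one enamine face, independently of the remote methyl-bearing centre of citronellal. The step needs regioselective enolization and retention of C4: only the methyl enolate reaches the aldehyde through a six-membered transition state (the other enolates would give four-membered rings), and the phase-transfer hydroxide conditions should close the ring faster than the aldehyde α-centre epimerizes, after which C4 is no longer α to a carbonyl.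

Step 2
Reactants: 5 penta-1,4-dien-3-ol
Product: 6 tert-butyl(dimethyl)(penta-1,4-dien-3-yloxy)silane
Conditions: t-BuMe2SiCl, imidazole, DMF, 23 °C
Reagents that add atoms: tert-butyldimethylsilyl chloride, CC(C)(C)[Si](C)(C)Cl
Why: Imidazole-promoted silylation of a secondary alcohol (silyl ether formation) should proceed without complication.

Step 3
Reactants: 6 tert-butyl(dimethyl)(penta-1,4-dien-3-yloxy)silane
Product: 8 3-(tert-butyldimethylsilyloxy)pent-4-en-1-ol (racemic), via alkylborane 7 (not isolated)
Conditions: 9-BBN (0.6 equiv), THF, 0 → 23 °C; then NaOH, H2O2, 0 °C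
Reagents that add atoms: hydrogen peroxide, OO
Why: 9-BBN adds anti-Markovnikov to one of the two equivalent vinyl groups (excess diene limits double addition) and alkaline peroxide gives the primary alcohol (hydroboration–oxidation); the carbinol centre becomes stereogenic as a racemate and is erased in step 9.

Step 4
Reactants: 8 3-(tert-butyldimethylsilyloxy)pent-4-en-1-ol
Product: 9 tert-butyl[(5-iodopent-1-en-3-yl)oxy]dimethylsilane (racemic)
Conditions: I2, PPh3, imidazole, CH2Cl2, 0 °C
Reagents that add atoms: iodine, II
Why: Appel-type iodination converts the primary alcohol into the iodide by SN2 displacement of the oxyphosphonium group and leaves the silyl ether and the olefin untouched.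

Step 5
Reactants: 4 (4R)-4-[(2S)-6-methylhept-5-en-2-yl]cyclohex-2-en-1-one; 9 tert-butyl[(5-iodopent-1-en-3-yl)oxy]dimethylsilane
Product: 11 (4R)-6-[3-(tert-butyldimethylsilyloxy)pent-4-en-1-yl]-4-[(2S)-6-methylhept-5-en-2-yl]cyclohex-2-en-1-one (epimers at C6 and at the silyloxy carbon), via lithium dienolate 10 (not isolated)
Conditions: LiN(i-Pr)2, THF, −78 °C; then 9, HMPA, −78 → −20 °C
Reagents that add atoms: none
Why: Kinetic deprotonation at the α′-CH2 (C6) gives the cross-conjugated dienolate, which is alkylated at C6 by the primary iodide (enolate alkylation) to bring in C7–C10; the C6 configuration is irrelevant because C6 becomes sp2 in step 7.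

Step 6
Reactants: 11 alkylated enone
Product: 12 (4R)-2-[3-(tert-butyldimethylsilyloxy)pent-4-en-1-yl]-4-[(2S)-6-methylhept-5-en-2-yl]cyclohexan-1-one (epimer mixture)
Conditions: LiBH(s-Bu)3, THF, −78 °C; then H2O
Reagents that add atoms: none
Why: The bulky trialkylborohydride delivers hydride to the unsubstituted β-carbon C3 rather than to the carbonyl (conjugate reduction of a β-unsubstituted cyclohexenone), turning the bond made in step 1 into the saturated C2–C3 unit of ring A.

Step 7
Reactants: 12 saturated ketone
Product: 14 (4S)-2-[3-(tert-butyldimethylsilyloxy)pent-4-en-1-yl]-4-[(2S)-6-methylhept-5-en-2-yl]cyclohex-2-en-1-one (epimers at the silyloxy carbon), via silyl enol ether 13 (not isolated)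
Conditions: BrMgN(i-Pr)2, Me3SiCl, Et3N, HMPA, Et2O, 23 °C; then Pd(OAc)2, MeCN, 23 °C
Reagents that add atoms: none
Why: The equilibrating magnesium amide/Me3SiCl conditions give the more substituted silyl enol ether (C1=C6), and Saegusa–Ito oxidation (palladation at C6, β-hydride elimination from C5) places the double bond at C5=C6, so that the enone now lies next to C4.

Step 8
Reactants: 14 transposed enone
Product: 16 (2S,3S,4S)-2-(3-hydroxypent-4-en-1-yl)-4-[(2S)-6-methylhept-5-en-2-yl]-3-vinylcyclohexan-1-one (carbinol epimers), via silyl enol ether 15 (not isolated)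
Conditions: CH2=CHMgBr, CuBr·SMe2 (20 mol %), Me3SiCl, HMPA, THF, −78 °C; then HF·pyridine, THF, −20 → 23 °C
Reagents that add atoms: vinylmagnesium bromide, C=C[Mg]Br
Why: Copper-catalysed conjugate addition places the vinyl group on C5 anti to the C4 side chain (trans-3,4 preference of 4-substituted cyclohexenones) and Me3SiCl traps the enolate, whose protodesilylation by HF·pyridine should deliver the proton to C6 anti to the adjacent pseudoaxial vinyl group (kinetic protonation to the cis-2,3 ketone) while the secondary silyl ether is cleaved.

Step 9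
Reactants: 16 hydroxy ketone
Product: 17 (2S,3S,4S)-4-[(2S)-6-methylhept-5-en-2-yl]-2-(3-oxopent-4-en-1-yl)-3-vinylcyclohexan-1-one
Conditions: Dess–Martin periodinane, CH2Cl2, 0 → 23 °C
Reagents that add atoms: none
Why: Periodinane oxidation of the allylic secondary alcohol gives the vinyl ketone at C9 under conditions that should not epimerize C6, and removes the racemic carbinol centre.

Step 10
Reactants: 17 vinyl ketone
Product: 18 (4S,4aS,9aS)-4-[(2S)-6-methylhept-5-en-2-yl]-3,4,4a,8,9,9a-hexahydro-1H-benzo[7]annulene-1,7(2H)-dione (cis-fused rings A and B)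
Conditions: second-generation Grubbs catalyst (5 mol %), CH2Cl2 (2 mM), 40 °C
Reagents that add atoms: none
Why: Ring-closing metathesis between the vinyl group on C5 and the vinyl ketone closes the seven-membered ring B as the (Z)-enone C9(=O)–C10=C11, the cis relationship at C5/C6 becoming the cis ring fusion, while the trisubstituted side-chain olefin is too hindered to compete.

Step 11
Reactants: 18 bicyclic enedione
Product: 19 the (E)-allylic alcohol of 18, side chain (2S,5E)-7-hydroxy-6-methylhept-5-en-2-yl
Conditions: SeO2 (20 mol %), t-BuOOH, salicylic acid (cat.), CH2Cl2, 23 °C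
Reagents that add atoms: selenium dioxide, O=[Se]=O; tert-butyl hydroperoxide, CC(C)(C)OO
Why: SeO2-catalysed allylic oxidation (ene reaction, then [2,3]-sigmatropic shift) attacks the electron-rich isopropylidene terminus at its (E)-methyl group, whereas the enone double bond is electron-poor and should stay untouched.

Step 12
Reactants: 19 allylic alcohol
Product: 20 the tert-butyldimethylsilyl ether of 19
Conditions: t-BuMe2SiCl, imidazole, CH2Cl2, 23 °C
Reagents that add atoms: tert-butyldimethylsilyl chloride, CC(C)(C)[Si](C)(C)Cl
Why: Silylation of the primary allylic alcohol protects it against the organometallic and titanium reagents of steps 14 and 15.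

Step 13
Reactants: 21 2,3-dibromoprop-1-ene
Product: 22 2-bromohexa-1,5-diene
Conditions: CH2=CHCH2MgBr, Et2O, 0 → 35 °C
Reagents that add atoms: allylmagnesium bromide, C=CC[Mg]Br
Why: The allyl Grignard reagent displaces the allylic bromide (SN2 and SN2′ give the same product) and leaves the vinylic bromide in place.

Step 14
Reactants: 20 silyl-protected enedione; 22 2-bromohexa-1,5-diene
Product: 24 the 5-(hexa-1,5-dien-2-yl)-5,6-dihydro derivative of 20 with the new group on C11 trans to the C4–C5 bond of ring A, via Grignard reagent 23 (not isolated)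
Conditions: 22, Mg, THF, 40 °C; CuBr·SMe2 (0.5 equiv per 23), THF, −78 → −40 °C; then 20, −78 → −40 °C; aqueous NH4Cl
Reagents that add atoms: none
Why: The alkenyl Gilman cuprate adds to the β-carbon C11 of the cycloheptenone from the convex face, anti to ring A at the adjacent C5 (conjugate addition trans to the γ-substituent), which sets C11 and brings in C12–C15 with the C15 methylene in place; a stoichiometric cuprate spares the saturated ketone.

Step 15
Reactants: 24 diketone
Product: 25 the bis(methylene) tetraene, C1 and C9 carbonyls of 24 replaced by C=CH2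
Conditions: Cp2TiMe2 (6 equiv), toluene, 70 °C, dark
Reagents that add atoms: dimethyltitanocene, C[Ti](C)(C1C=CC=C1)C1C=CC=C1
Why: Thermolysis of Cp2TiMe2 gives Cp2Ti=CH2, which methylenates both ketones under non-basic conditions (Petasis olefination), so that the epimerizable C6 centre is fixed without equilibration.

Step 16
Reactants: 25 tetraene
Product: 26 the tert-butyldimethylsilyl ether of the target
Conditions: second-generation Hoveyda–Grubbs catalyst (10 mol %), toluene (1 mM), 80 °C
Reagents that add atoms: none
Why: Ring-closing metathesis between the terminal vinyl group and the exocyclic methylene on C9 closes ring C and creates the C9=C12 bridgehead olefin, (Z) in ring C and (E) in the ten-membered perimeter as a bicyclo[4.4.1]undecene allows; closure onto the other two methylene groups would give four- or eight-membered rings.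

Step 17
Reactants: 26 silyl ether
Product: 27 CNP0264710.1 (target)
Conditions: Bu4NF, THF, 23 °C
Reagents that add atoms: none
Why: Fluoride cleaves the primary silyl ether (desilylation) without touching the four olefins or any stereocentre.

Compound list
1 | (S)-citronellal, (3S)-3,7-dimethyloct-6-enal | O=CC[C@@H](C)CCC=C(C)C | starting material
2 | methyl vinyl ketone (but-3-en-2-one) | CC(=O)C=C | starting material
3 | (2R,3S)-3,7-dimethyl-2-(3-oxobutyl)oct-6-enal | O=C[C@@H]([C@@H](C)CCC=C(C)C)CCC(C)=O | intermediate (not isolated)
4 | (4R)-4-[(2S)-6-methylhept-5-en-2-yl]cyclohex-2-en-1-one | O=C1C=C[C@@H]([C@@H](C)CCC=C(C)C)CC1 | intermediate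
5 | penta-1,4-dien-3-ol | C=CC(O)C=C | starting material
6 | tert-butyl(dimethyl)(penta-1,4-dien-3-yloxy)silane | C=CC(O[Si](C)(C)C(C)(C)C)C=C | intermediate
7 | 9-[3-(tert-butyldimethylsilyloxy)pent-4-en-1-yl]-9-borabicyclo[3.3.1]nonane (racemic) | C=CC(O[Si](C)(C)C(C)(C)C)CCB1C2CCCC1CCC2 | intermediate (not isolated)
8 | 3-(tert-butyldimethylsilyloxy)pent-4-en-1-ol (racemic) | OCCC(O[Si](C)(C)C(C)(C)C)C=C | intermediate
9 | tert-butyl[(5-iodopent-1-en-3-yl)oxy]dimethylsilane (racemic) | ICCC(O[Si](C)(C)C(C)(C)C)C=C | intermediate
10 | lithium dienolate of 4 (O-lithio; C1=C6 and C2=C3) | [Li]OC1=CC[C@H]([C@@H](C)CCC=C(C)C)C=C1 | intermediate (not isolated)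
11 | (4R)-6-[3-(tert-butyldimethylsilyloxy)pent-4-en-1-yl]-4-[(2S)-6-methylhept-5-en-2-yl]cyclohex-2-en-1-one (epimers at C6 and the silyloxy carbon) | O=C1C=C[C@@H]([C@@H](C)CCC=C(C)C)CC1CCC(O[Si](C)(C)C(C)(C)C)C=C | intermediate
12 | (4R)-2-[3-(tert-butyldimethylsilyloxy)pent-4-en-1-yl]-4-[(2S)-6-methylhept-5-en-2-yl]cyclohexan-1-one (epimers at C2 and the silyloxy carbon) | O=C1CC[C@@H]([C@@H](C)CCC=C(C)C)CC1CCC(O[Si](C)(C)C(C)(C)C)C=C | intermediate
13 | trimethylsilyl enol ether of 12 toward the substituted α-carbon | C[Si](C)(C)OC1=C(CCC(O[Si](C)(C)C(C)(C)C)C=C)C[C@H]([C@@H](C)CCC=C(C)C)CC1 | intermediate (not isolated)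
14 | (4S)-2-[3-(tert-butyldimethylsilyloxy)pent-4-en-1-yl]-4-[(2S)-6-methylhept-5-en-2-yl]cyclohex-2-en-1-one (epimers at the silyloxy carbon) | O=C1CC[C@@H]([C@@H](C)CCC=C(C)C)C=C1CCC(O[Si](C)(C)C(C)(C)C)C=C | intermediate
15 | trimethylsilyl enol ether (C1=C2) of the 3-vinyl adduct of 14, vinyl trans to the C4 side chain | C[Si](C)(C)OC1=C(CCC(O[Si](C)(C)C(C)(C)C)C=C)[C@@H](C=C)[C@H]([C@@H](C)CCC=C(C)C)CC1 | intermediate (not isolated)
16 | (2S,3S,4S)-2-(3-hydroxypent-4-en-1-yl)-4-[(2S)-6-methylhept-5-en-2-yl]-3-vinylcyclohexan-1-one (2,3-cis, 3,4-trans; carbinol epimers) | O=C1CC[C@@H]([C@@H](C)CCC=C(C)C)[C@H](C=C)[C@@H]1CCC(O)C=C | intermediate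
17 | (2S,3S,4S)-4-[(2S)-6-methylhept-5-en-2-yl]-2-(3-oxopent-4-en-1-yl)-3-vinylcyclohexan-1-one | O=C1CC[C@@H]([C@@H](C)CCC=C(C)C)[C@H](C=C)[C@@H]1CCC(=O)C=C | intermediate
18 | (4S,4aS,9aS)-4-[(2S)-6-methylhept-5-en-2-yl]-3,4,4a,8,9,9a-hexahydro-1H-benzo[7]annulene-1,7(2H)-dione | O=C1CC[C@@H]([C@@H](C)CCC=C(C)C)[C@H]2[C@@H]1CCC(=O)C=C2 | intermediate
19 | 18 with the side chain oxidized to (2S,5E)-7-hydroxy-6-methylhept-5-en-2-yl | O=C1CC[C@@H]([C@@H](C)CC/C=C(\C)CO)[C@H]2[C@@H]1CCC(=O)C=C2 | intermediate
20 | tert-butyldimethylsilyl ether of 19 | O=C1CC[C@@H]([C@@H](C)CC/C=C(\C)CO[Si](C)(C)C(C)(C)C)[C@H]2[C@@H]1CCC(=O)C=C2 | intermediate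
21 | 2,3-dibromoprop-1-ene | BrCC(Br)=C | starting material
22 | 2-bromohexa-1,5-diene | C=CCCC(Br)=C | intermediate
23 | hexa-1,5-dien-2-ylmagnesium bromide | C=CCCC(=C)[Mg]Br | intermediate (not isolated)
24 | cis-fused decahydrobenzo[7]annulene-1,7-dione carrying the silyl-protected side chain at C4 and a hexa-1,5-dien-2-yl group at C11 (trans to the C4–C5 bond) | O=C1CC[C@@H]([C@@H](C)CC/C=C(\C)CO[Si](C)(C)C(C)(C)C)[C@H]2[C@@H]1CCC(=O)C[C@@H]2C(=C)CCC=C | intermediate
25 | bis(methylene) analogue of 24 (C1=CH2 and C9=CH2) | C=C1CC[C@@H]([C@@H](C)CC/C=C(\C)CO[Si](C)(C)C(C)(C)C)[C@H]2[C@@H]1CCC(=C)C[C@@H]2C(=C)CCC=C | intermediate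
26 | tert-butyldimethylsilyl ether of the target | C=C1CC[C@@H]([C@@H](C)CC/C=C(\C)CO[Si](C)(C)C(C)(C)C)[C@H]2[C@@H]1CCC1=CCCC(=C)[C@H]2C1 | intermediate
27 | CNP0264710.1 | C=C1CC[C@@H]([C@@H](C)CC/C=C(\C)CO)[C@H]2[C@@H]1CCC1=CCCC(=C)[C@H]2C1 | target

Total step count: 17. Longest linear sequence: 15 steps (from 5 through steps 2–12 and 14–17).

Steps most likely to fail

Step 16. The ruthenium carbene formed at the terminal vinyl group may fail to engage the hindered 1,1-disubstituted methylene on C9, so that intermolecular cross-metathesis (dimerization) or olefin migration overtakes closure of the strained bridged ring. The fallback closes ring C by carbonyl olefination instead of olefin–olefin metathesis and sets out from diketone 24. One equivalent of Mo(=CHCMe2Ph)(=N-2,6-i-Pr2C6H3)[OCMe(CF3)2]2 in benzene should exchange with the terminal vinyl group, and the molybdenum alkylidene so formed should olefinate the C9 ketone across the ring (stoichiometric olefin–ketone ring closure; the C1 ketone would need an eight-membered ring) to give tricyclic ketone F1. Cp2TiMe2 then methylenates the remaining C1 ketone and the route is rejoined at 26.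

Step 8. The proton may reach C6 from both faces, or C6 may epimerize during the desilylation, so that the more stable trans-2,3 ketone accumulates. The fallback replaces kinetic protonation by thermodynamic control in a derivative and sets out from the C6-epimer mixture of 16. Condensation with pyrrolidine (TsOH cat., benzene, water removal) should give the less substituted pyrrolidine enamine F2. In it, allylic 1,3-strain against the pyrrolidine ring forces the C6 substituent axial, that is cis to the equatorial vinyl group, and equilibration through the iminium ion funnels both epimers into this form. Buffered hydrolysis (AcOH, NaOAc, H2O, 0 °C) then returns the cis ketone 16.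

Step 14. The bulky alkenyl cuprate may decompose or add too slowly to the γ-branched cycloheptenone, so that enolization or attack on the saturated ketone takes over. The fallback brings in the same carbons as an acyl radical and sets out from 20. Pent-4-enal with (n-Bu4N)4[W10O32] (2 mol %) in MeCN under 365 nm light (photocatalytic hydroacylation, radical conjugate addition anti to ring A) should give triketone F3. Cp2TiMe2 then converts all three ketones into methylene groups and the route is rejoined at 25.

Further compounds
F1 | step 16 | tricyclic ketone: 26 with C1=O in place of C1=CH2 | O=C1CC[C@@H]([C@@H](C)CC/C=C(\C)CO[Si](C)(C)C(C)(C)C)[C@H]2[C@@H]1CCC1=CCCC(=C)[C@H]2C1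
F2 | step 8 | pyrrolidine enamine of 16 (double bond C1=C2 of ring A, C6 substituent axial and cis to vinyl) | C1CCN(C1)C1=CC[C@@H]([C@@H](C)CCC=C(C)C)[C@H](C=C)[C@@H]1CCC(O)C=C
F3 | step 14 | triketone: 24 with a pent-4-enoyl group on C11 (C15=O in place of C15=CH2) | O=C1CC[C@@H]([C@@H](C)CC/C=C(\C)CO[Si](C)(C)C(C)(C)C)[C@H]2[C@@H]1CCC(=O)C[C@@H]2C(=O)CCC=C
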